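**Assumption (one line):** the SMILES decodes to (2S,2″S,3″S) with the C2″ aryl group cis to the spiro ether oxygen O1″ and trans to the C4″ ketone. Locants: flavan unit = O1, C2–C8a; second unit = C2″ (ArCH–O7), C3″ (spiro C), C4″ (C=O).

## Retrosynthetic overview
1. The biomimetic union of a flavan with an aurone/chalcone C15 unit (Friedel–Crafts or oxidative [3+2]) is avoided. The second flavonoid is cut instead into a C6–C2 piece (acetophenone) and a C1–C6 piece (a benzyl ether).
2. The last ring, the benzofuranone, closes at O1″–C3″ by enolate iodination and phenoxide SN2. The spiro centre is relayed from C2″.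
3. Key step: the C2″–C3″ bond forms by diastereoselective Rh(II)-carbene 1,5-C–H insertion into the O7 4-(benzyloxy)benzyl "protecting group", which becomes the C2″ aryl unit. This closes the dihydrofuran, the second ring.
4. The C8–C3″ bond comes from Pd α-arylation of a phloroacetophenone ether with an 8-bromoflavan, followed by Regitz diazo transfer.
5. The first ring, the (2S)-chroman, comes from aldol condensation, tandem asymmetric transfer hydrogenation, invertive Mitsunobu closure and C8-selective NBS bromination.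

## Route

**Step 1**
Reactants: 1, 2,4,6-trihydroxybenzaldehyde; 2, 4-(benzyloxy)benzyl chloride (2.05 equiv)
Product: 3, 4,6-bis{[4-(benzyloxy)benzyl]oxy}-2-hydroxybenzaldehyde
Conditions: K2CO3 (2.2 equiv), NaI (cat.), DMF, rt → 40 °C
Reagents that add atoms: 4-(benzyloxy)benzyl chloride, ClCc1ccc(OCc2ccccc2)cc1
Why: Williamson etherification, in which weak base and two equivalents of halide leave free the one OH that is hydrogen-bonded to the formyl group; no stereocentre is formed.

**Step 2**
Reactants: 3; 4, 4′-(benzyloxy)acetophenone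
Product: 5, (E)-1-[4-(benzyloxy)phenyl]-3-(4,6-bis{[4-(benzyloxy)benzyl]oxy}-2-hydroxyphenyl)prop-2-en-1-one
Conditions: KOH (50% aq), EtOH/THF, 45 °C; AcOH work-up
Reagents that add atoms: 4′-(benzyloxy)acetophenone, CC(=O)c1ccc(OCc2ccccc2)cc1
Why: Claisen–Schmidt aldol condensation gives the conjugated E-enone after irreversible E1cB loss of water, which compensates for the low electrophilicity of the phenoxide-aldehyde.

**Step 3**
Reactants: 5
Product: 6, (1R)-1-[4-(benzyloxy)phenyl]-3-(4,6-bis{[4-(benzyloxy)benzyl]oxy}-2-hydroxyphenyl)propan-1-ol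
Conditions: RuCl(p-cymene)[(R,R)-TsDPEN] (2 mol %), HCO2Na, MeOH/H2O/THF, 50 °C
Reagents that add atoms: none
Why: Tandem Noyori–Ikariya transfer hydrogenation reduces the chalcone C=C first and then the aryl ketone, and the (R,R)-catalyst delivers hydride to give the (R)-carbinol as it does for aryl alkyl ketones; benzyl ethers are untouched.

**Step 4**
Reactants: 6
Product: 7, (2S)-2-[4-(benzyloxy)phenyl]-5,7-bis{[4-(benzyloxy)benzyl]oxy}chromane
Conditions: PPh3, DIAD, THF, 0 °C → rt
Reagents that add atoms: none
Why: Intramolecular Mitsunobu etherification, in which the only free phenol displaces the activated carbinol by SN2, so (R)-alcohol becomes (2S)-flavan with inversion.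

**Step 5**
Reactants: 7; 8, N-bromosuccinimide (1.0 equiv)
Product: 9, (2S)-8-bromo-2-[4-(benzyloxy)phenyl]-5,7-bis{[4-(benzyloxy)benzyl]oxy}chromane
Conditions: CH2Cl2, −78 → −20 °C, dark
Reagents that add atoms: NBS, O=C1CCC(=O)N1Br
Why: Electrophilic aromatic bromination occurs on the trialkoxy A-ring at C8, which is flanked by the ring oxygen and is less hindered than C6 between two ArCH2O groups, matching the known selectivity of 5,7-di-O-benzyl flavans.

**Step 6**
Reactants: 10, 2′,4′,6′-trihydroxyacetophenone; 11, benzyl bromide (2.1 equiv)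
Product: 12, 1-[2,4-bis(benzyloxy)-6-hydroxyphenyl]ethan-1-one
Conditions: K2CO3, acetone, reflux
Reagents that add atoms: benzyl bromide, BrCc1ccccc1
Why: Williamson etherification stops at the dibenzyl ether because the remaining OH is chelated to the ketone.

**Step 7**
Reactants: 12; 13, triisopropylsilyl triflate
Product: 14, 1-[2,4-bis(benzyloxy)-6-(triisopropylsilyloxy)phenyl]ethan-1-one
Conditions: 2,6-lutidine, CH2Cl2, 0 °C
Reagents that add atoms: TIPSOTf, CC(C)[Si](C(C)C)(C(C)C)OS(=O)(=O)C(F)(F)F
Why: O-silylation installs a bulky, weakly Lewis-basic, fluoride-labile mask on the future O1″ that is orthogonal to every benzyl-type ether and needs no Lewis acid for removal.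

**Step 8**
Reactants: 9; 14 (1.2 equiv)
Product: 15, 2-{(2S)-2-[4-(benzyloxy)phenyl]-5,7-bis{[4-(benzyloxy)benzyl]oxy}chroman-8-yl}-1-[2,4-bis(benzyloxy)-6-(triisopropylsilyloxy)phenyl]ethan-1-one
Conditions: Pd2(dba)3 (2.5 mol %), XPhos (10 mol %), K3PO4, toluene, 100 °C
Reagents that add atoms: none beyond reactants 9 and 14
Why: Buchwald–Hartwig ketone α-arylation, in which a bulky biaryl phosphine allows oxidative addition and reductive elimination at a di-ortho-alkoxy aryl bromide, and the hindered, more acidic product enolate prevents diarylation.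

**Step 9**
Reactants: 15; 16, 4-acetamidobenzenesulfonyl azide (p-ABSA)
Product: 17, the 2-diazo derivative of 15, Ar″C(=O)–C(=N2)–(flavan-8-yl)
Conditions: DBU, MeCN/THF, 0 °C → rt; Et3N-deactivated silica
Reagents that add atoms: p-ABSA, CC(=O)Nc1ccc(cc1)S(=O)(=O)N=[N+]=[N-]
Why: Regitz diazo transfer works on a deoxybenzoin methylene that is acidic enough for DBU; ethers, the silyl ether and C2 are inert.

**Step 10 (key step)**
Reactants: 17
Product: 18, [(2S,8R,9R)-2,8-bis[4-(benzyloxy)phenyl]-5-{[4-(benzyloxy)benzyl]oxy}-3,4,8,9-tetrahydro-2H-furo[2,3-h]chromen-9-yl][2,4-bis(benzyloxy)-6-(triisopropylsilyloxy)phenyl]methanone. This is 2″R,3″R, trans. The 2″R descriptor is the same spatial arrangement as 2″S in the target, because the CIP priority of C3″ changes.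
Conditions: Rh2(S-PTAD)4 (1 mol %), toluene, −40 → 0 °C; then DBU (10 mol %), rt. The sense of induction is confirmed on the first run; the antipodal catalyst is equally available.
Reagents that add atoms: none
Why: Intramolecular 1,5-C–H insertion of a Rh(II) donor/acceptor carbene, where the only reachable activated C–H bonds are the two diastereotopic benzylic, α-oxy hydrogens of O7–CH2Ar (flavan H-2 points away from C8), so the chiral carboxylate pocket selects one in a concerted insertion that fixes C2″ under catalyst control, low temperature keeps oxonium-ylide formation at the flanking aryl ethers non-productive, and DBU converges the labile C3″–H centre to trans.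

**Step 11**
Reactants: 18
Product: 19, the 6-hydroxy (desilylated) analogue of 18, (2S,2″R,3″R)
Conditions: TBAF, AcOH, THF, 0 °C
Reagents that add atoms: none
Why: Fluoride desilylation of an activated aryl silyl ether under buffered conditions leaves benzyl ethers and C2″ untouched, and any C3″ epimerisation is irrelevant.

**Step 12**
Reactants: 19
Product: 20, penta-O-protected daphnodorin C, (2S,2″S,3″S): 4,6-bis(benzyloxy)benzofuran-3-one spiro-fused at C3″, with 5-O-[4-(benzyloxy)benzyl] and both 4-(benzyloxy)phenyl groups retained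
Conditions: KHMDS (2.2 equiv), THF, −78 °C; I2 (1.05 equiv), −78 → −20 °C
Reagents that add atoms: none (iodine is lost as KI)
Why: Enolate α-iodination followed by 5-exo-tet intramolecular Williamson closure (the classical coumaranone synthesis), where iodine adds anti to the C2″ aryl group and the adjacent phenoxide displaces it with inversion to place O1″ cis to the aryl and C4″=O trans as in the target; an SN1-like path converges on the same isomer for steric reasons, and the syn H-2″/I relationship disfavours E2 aromatisation.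

**Step 13**
Reactants: 20
Product: 21, daphnodorin C
Conditions: H2 (1 atm), Pd(OH)2/C, THF/MeOH, rt, monitored closely
Reagents that add atoms: none
Why: Catalytic hydrogenolysis cleaves the four ArO–Bn ethers and the 5-O-(4-benzyloxybenzyl) ether (lost as toluene and p-cresol) much faster than the hindered cyclic C2–O1 and C2″–O7 bonds or the vinylogous-ester ketone; neutral conditions leave all three stereocentres untouched.

## Compound list
1 | 2,4,6-trihydroxybenzaldehyde | O=Cc1c(O)cc(O)cc1O | starting material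
2 | 4-(benzyloxy)benzyl chloride | ClCc1ccc(OCc2ccccc2)cc1 | starting material
3 | 4,6-bis{[4-(benzyloxy)benzyl]oxy}-2-hydroxybenzaldehyde | O=Cc1c(O)cc(OCc2ccc(OCc3ccccc3)cc2)cc1OCc1ccc(OCc2ccccc2)cc1 | intermediate
4 | 4′-(benzyloxy)acetophenone | CC(=O)c1ccc(OCc2ccccc2)cc1 | starting material
5 | (E)-2-hydroxy retro-chalcone | O=C(/C=C/c1c(O)cc(OCc2ccc(OCc3ccccc3)cc2)cc1OCc1ccc(OCc2ccccc2)cc1)c1ccc(OCc2ccccc2)cc1 | intermediate
6 | (1R)-1,3-diarylpropan-1-ol | O[C@H](CCc1c(O)cc(OCc2ccc(OCc3ccccc3)cc2)cc1OCc1ccc(OCc2ccccc2)cc1)c1ccc(OCc2ccccc2)cc1 | intermediate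
7 | (2S)-protected 5,7,4′-trihydroxyflavan | c1c(OCc2ccc(OCc3ccccc3)cc2)cc(OCc2ccc(OCc3ccccc3)cc2)c2c1O[C@H](c1ccc(OCc3ccccc3)cc1)CC2 | intermediate
8 | N-bromosuccinimide | O=C1CCC(=O)N1Br | starting material (reagent)
9 | (2S)-8-bromoflavan | Brc1c(OCc2ccc(OCc3ccccc3)cc2)cc(OCc2ccc(OCc3ccccc3)cc2)c2c1O[C@H](c1ccc(OCc3ccccc3)cc1)CC2 | intermediate
10 | 2′,4′,6′-trihydroxyacetophenone | CC(=O)c1c(O)cc(O)cc1O | starting material
11 | benzyl bromide | BrCc1ccccc1 | starting material (reagent)
12 | 1-[2,4-bis(benzyloxy)-6-hydroxyphenyl]ethanone | CC(=O)c1c(O)cc(OCc2ccccc2)cc1OCc1ccccc1 | intermediate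
13 | triisopropylsilyl triflate | CC(C)[Si](C(C)C)(C(C)C)OS(=O)(=O)C(F)(F)F | starting material (reagent)
14 | 1-[2,4-bis(benzyloxy)-6-(TIPSO)phenyl]ethanone | CC(=O)c1c(O[Si](C(C)C)(C(C)C)C(C)C)cc(OCc2ccccc2)cc1OCc1ccccc1 | intermediate
15 | (2S)-deoxybenzoin | O=C(Cc1c(OCc2ccc(OCc3ccccc3)cc2)cc(OCc2ccc(OCc3ccccc3)cc2)c2c1O[C@H](c1ccc(OCc3ccccc3)cc1)CC2)c1c(O[Si](C(C)C)(C(C)C)C(C)C)cc(OCc2ccccc2)cc1OCc1ccccc1 | intermediate
16 | 4-acetamidobenzenesulfonyl azide | CC(=O)Nc1ccc(cc1)S(=O)(=O)N=[N+]=[N-] | starting material (reagent)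
17 | (2S)-α-aryl-α-diazoketone | O=C(C(=[N+]=[N-])c1c(OCc2ccc(OCc3ccccc3)cc2)cc(OCc2ccc(OCc3ccccc3)cc2)c2c1O[C@H](c1ccc(OCc3ccccc3)cc1)CC2)c1c(O[Si](C(C)C)(C(C)C)C(C)C)cc(OCc2ccccc2)cc1OCc1ccccc1 | intermediate
18 | (2S,2″R,3″R)-trans-2″-aryl-3″-aroyl-dihydrofuro-flavan, TIPS ether | O=C(c1c(O[Si](C(C)C)(C(C)C)C(C)C)cc(OCc2ccccc2)cc1OCc1ccccc1)[C@@H]1c2c(cc(OCc3ccc(OCc4ccccc4)cc3)c3c2O[C@H](c2ccc(OCc4ccccc4)cc2)CC3)O[C@H]1c1ccc(OCc2ccccc2)cc1 | intermediate
19 | (2S,2″R,3″R)-free ortho-phenol of 18 | O=C(c1c(O)cc(OCc2ccccc2)cc1OCc1ccccc1)[C@@H]1c2c(cc(OCc3ccc(OCc4ccccc4)cc3)c3c2O[C@H](c2ccc(OCc4ccccc4)cc2)CC3)O[C@H]1c1ccc(OCc2ccccc2)cc1 | intermediate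
20 | (2S,2″S,3″S)-protected daphnodorin C | O=C1c2c(OCc3ccccc3)cc(OCc3ccccc3)cc2O[C@]12c1c(cc(OCc3ccc(OCc4ccccc4)cc3)c3c1O[C@H](c1ccc(OCc4ccccc4)cc1)CC3)O[C@H]2c1ccc(OCc2ccccc2)cc1 | intermediate
21 | daphnodorin C | O=C1c2c(O)cc(O)cc2O[C@]12c1c(cc(O)c3c1O[C@H](c1ccc(O)cc1)CC3)O[C@H]2c1ccc(O)cc1 | target

## Totals and risks
Total steps: 13. Longest linear sequence: 11 (steps 1–5, then 8–13).

Steps most likely to fail:

1. **Step 10 (C–H insertion).**
   - Risks: oxonium-ylide formation with [1,2]-benzyl shift at the ortho OBn group of the aroyl unit, and modest selectivity from a doubly ortho-substituted diaryl diazoketone.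
   - Fallback: change the acceptor. Couple 9 with the zinc enolate of methyl acetate, carry out diazo transfer, and run the insertion on the aryldiazoacetate, which has no flanking aryl ethers. Then build the ketone afterwards (DIBAL-H to the aldehyde, addition of the 2-lithio-1,5-bis(benzyloxy)-3-(TIPSO)benzene, DMP oxidation) to rejoin at 18.

2. **Step 12 (spiro-etherification).**
   - Risk: ionisation of the tertiary iodide and loss of H-2″ to give the aromatic 3-aroylbenzofuran.
   - Fallback: never place a leaving group on C3″. Use the 2-fluoro analogue of 14 and the antipodal Rh catalyst. Hydroxylate the enolate with a Davis oxaziridine (anti to the aryl group), then close the O1″–aryl bond by alkoxide SNAr. After debenzylation, equilibrate C2″ through the p-quinone methide to the isomer with O1″ cis to the aryl group.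

3. **Step 8 (α-arylation).**
   - Risk: slow coupling of the very electron-rich, di-ortho-alkoxy bromide, and O→O silyl migration in the enolate.
   - Fallback: reverse the polarity. Carry out Br/Li exchange on 9, form the cuprate and allylate it, then cleave by Lemieux–Johnson oxidation to the 8-arylacetaldehyde. Add the aryllithium derived from the A″ ring and oxidise with DMP to reach 15.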